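(Readings and results were generated by integration for an exercise; noise was put on by code.)

4 questions stand on cedar, ash and maple, and a ledger answers them: where each unit of L has gone at the end.

| flask | D | L | remark | time |
|---|---|---|---|---|
| gamma | 0.020 M | 0.020 M | run made earlier |  |
| beta | 0.010 M | 0.020 M | run made earlier |  |
| theta | 0.040 M | 0.020 M | run made earlier |  |
| cedar | 0.020 M | 0.0200 M | everything together at the start | 6.0 min |
| ash | 0.020 M (fed, over 5.0 min) | 0.0200 M | all else is in the flask from the start; the feed brings no volume worth counting | 6.0 min |
| maple | 0.020 M | 0.0200 M (fed, over 5.0 min) | all else is in the flask from the start; the feed brings no volume worth counting | 6.0 min |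

- gamma (time / min: E / %): 0.500: 56.5; 0.833: 69.1; 1.50: 79.7; 3.00: 88.7; 6.00: 93.8
- beta (time / min: E / %): 0.250: 41.9; 0.500: 66.2; 1.00: 84.3; 2.00: 97.5; 4.00: 98.0
- theta (time / min: E / %): 0.250: 31.1; 0.500: 42.0; 1.00: 46.1; 2.00: 50.0; 4.00: 49.7

(scatter of a reading: 1 percentage point)

1. which flask leads in amount of E, in percent of the D charged ("all alike" within 1.5 percentage points) (cedar / ash / maple / all alike)
2. how much E is there at the end, in percent of the D charged: cedar
3. how much E is there at the end, in percent of the D charged: ash
4. how much E is there at the end, in percent of the D charged: maple



- First entry, L turned into E. In the theta run, with D at 0.040 M and L at 0.020 M, E reads 50.0 % of the D charged at 2.00 min, which is 0.0200 M. So one L gives one E, and L there is the limiting reagent.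
- Second entry, L unspent. In the gamma run, with equal charges, the reciprocal of the share left climbs steadily. The slope reads 2.60 /min at 0.500 min and 2.62 /min at 3.00 min, so it can be frozen at the latter value.
- Cedar starts with that reciprocal at one, so after 6.0 min the reckoned share left is 5.99 %, and the reckoned E is 94.0 %.
- In ash and maple, reckoned with that slope and a rate in proportion to D times L, the excess of the reagent charged over the reagent fed shrinks steadily and closes at the end of the feed. Integrating gives each moment a weight, half a bell curve going back from that end, of width sqrt(feed time / slope) = 1.38 min, shorter than the feed, so the late stretch counts; the area under it is about 1.25 times that width.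
- A feed of 5.0 min is therefore worth 1.73 min of mixed flask, less than the feed itself. This is the equal time: the time, counted from a reciprocal of zero, over which a mixed flask gains what the feed gains.
- With the remaining 1.00 min added, this reckoning closes the books for ash and maple alike: 14.0 % left, E 86.0 %. Cedar leaves less.
- The forecast has cedar leading, with 94 % for cedar, 86 % for ash and 86 % for maple, and of the feeds it says “the rate is symmetric in D and L and the amounts are equal, so both feeds give the same result”.
- The flasks give 94.0 % for cedar, 87.0 % for ash and 84.2 % for maple, so cedar leads.

    D ⇌ G (K = 4.90, k = 0.329 /s)
    D + L ⇌ J (K = 25.7 /M, k = 0.373 /M/s)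
    L + G → E (k = 3.26 /M/s)
    D + G → X (k = 0.103 /M/s)

- At the end maple holds X at 6.86 % of the D charged, ash 0.383 %, each X counted as two in these percentages. The equal time put L unspent at 14.0 %; ash shows 13 %, maple 16 %.
- Maple left until 10 min is reckoned, with the equal time, at 5.68 % of L left and E 94.3 %. The computed flask gives E 91.0 %, with L 9.01 % and X 6.90 %.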